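**Plan**

- Retrosynthesis: after removal of the three aryl silyl ethers and the C3 ester, ring C is cut at O1–C2 and C4–C3 in one retro-[4+2]. This gives a ring A ortho-quinone ketene and a ring B (E)-enol ester; the enol ester is cut at its vinyl C–O bond and the geranyl chain at its aryl–CH2 bond.
- Enabling feature: in ring C the atoms O1, C8a, C4a and C4 are a salicyloyl unit of ring A, that is a latent 1-oxadiene O1=C8a–C4a=C4(=O). C2–C3 is a two-carbon unit whose C3 bears oxygen and whose C2 is benzylic and para to the 4'-oxygen of ring B, so C3 is the nucleophilic end and C2 the cation-stabilising end.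
- Forward order: ring A acid 6 from 2-methylresorcinol (symmetry plus a sterically governed C–H borylation place the methyl group between O5 and O7 and para to O1). Ring B enol ester 16 from 4-iodophenol (geranyl chain, alkyne, E-alkenylboron, C–O coupling). Ring C is closed in step 10, followed by two deprotections.
- Stereochemistry: 2,3-trans from the E-enol ester; absolute configuration from the (S)-O-methylmandelate on the enol oxygen (face selection at C3, diastereomers separable); the E-geranyl alkene comes unchanged from geranyl bromide.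

Key step: step 10

Remark: the facial sense of the (S)-mandelate in step 10 is assumed by analogy with mandelate esters of dienols; if the major trans-adduct proves to be (2S,3S), the (R)-acid is used in step 9 and nothing else changes.
Abbreviations: TBS = tert-butyldimethylsilyl, TIPS = triisopropylsilyl, geranyl = (2E)-3,7-dimethylocta-2,6-dien-1-yl.

**Route**

Step 1
Reactants: 1 2-methylresorcinol (2-methylbenzene-1,3-diol)
Product: 2 1,3-bis(tert-butyldimethylsilyloxy)-2-methylbenzene
Conditions: TBSCl, imidazole, DMF, rt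
Reagents that add atoms: tert-butyldimethylsilyl chloride CC(C)(C)[Si](C)(C)Cl
Why: Silyl ether formation masks the future O5 and O7 with one fluoride-labile group and keeps the ring symmetric, so that the next step meets only one unhindered C–H.

Step 2
Reactants: 2 1,3-bis(tert-butyldimethylsilyloxy)-2-methylbenzene
Product: 4 3,5-bis(tert-butyldimethylsilyloxy)-4-methylphenol, via aryl pinacol boronate 3 (not isolated)
Conditions: [Ir(OMe)(cod)]2 (cat.), 4,4'-di-tert-butyl-2,2'-bipyridine, HBpin, hexane, 60 °C; then Oxone (2KHSO5·KHSO4·K2SO4), acetone/H2O, rt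
Reagents that add atoms: potassium peroxymonosulfate KHSO5 OOS(=O)(=O)[O-].[K+]
Why: Iridium-catalysed C–H borylation is governed by sterics and should go only to the C–H para to the methyl group (the one position without an ortho substituent), and oxidation of the C–B bond turns that position into the phenol oxygen that becomes O1.

Step 3
Reactants: 4 3,5-bis(tert-butyldimethylsilyloxy)-4-methylphenol
Product: 5 6-hydroxy-2,4-bis(tert-butyldimethylsilyloxy)-3-methylbenzaldehyde
Conditions: MgCl2, Et3N, paraformaldehyde, MeCN, reflux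
Reagents that add atoms: paraformaldehyde (as formaldehyde) C=O
Why: Casnati–Skattebøl ortho-formylation through the magnesium phenoxide puts the future C4 next to the free OH; the two ortho positions are equivalent and the para position carries the methyl group, so one aldehyde is expected.

Step 4
Reactants: 5 6-hydroxy-2,4-bis(tert-butyldimethylsilyloxy)-3-methylbenzaldehyde
Product: 6 6-hydroxy-2,4-bis(tert-butyldimethylsilyloxy)-3-methylbenzoic acid
Conditions: NaClO2, NaH2PO4, 2-methyl-2-butene, t-BuOH/THF/H2O, 0 °C → rt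
Reagents that add atoms: sodium chlorite NaClO2 [Na+].[O-]Cl=O
Why: Pinnick oxidation with an alkene as hypochlorite scavenger should take the electron-rich salicylaldehyde to the acid without ring chlorination and without touching the silyl ethers.

Step 5
Reactants: 7 4-iodophenol (in excess); 8 geranyl bromide [(2E)-1-bromo-3,7-dimethylocta-2,6-diene]
Product: 9 2-[(2E)-3,7-dimethylocta-2,6-dien-1-yl]-4-iodophenol
Conditions: NaH, PhMe, 0 °C → rt
Reagents that add atoms: none
Why: C-alkylation of the sodium phenoxide as a tight ion pair in toluene should direct the allylic bromide to the ortho carbon (para is blocked by iodine) by SN2 attack at the primary carbon, which keeps the E-alkene of geranyl bromide.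

Step 6
Reactants: 9 2-[(2E)-3,7-dimethylocta-2,6-dien-1-yl]-4-iodophenol
Product: 10 [2-geranyl-4-iodophenoxy]triisopropylsilane
Conditions: TIPSCl, imidazole, DMF, rt
Reagents that add atoms: triisopropylsilyl chloride CC(C)[Si](Cl)(C(C)C)C(C)C
Why: Silyl ether formation; the TIPS group keeps the para oxygen a strong donor for step 10, should survive carbonate/methanol and brief bifluoride in steps 7 and 8, and leaves with the other silyl groups at the end.

Step 7
Reactants: 10 [2-geranyl-4-iodophenoxy]triisopropylsilane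
Product: 12 [4-ethynyl-2-geranylphenoxy]triisopropylsilane, via silylated alkyne 11 (not isolated)
Conditions: PdCl2(PPh3)2 (cat.), CuI (cat.), trimethylsilylacetylene, Et3N, THF, rt; then K2CO3 (cat.), MeOH, rt
Reagents that add atoms: ethynyltrimethylsilane C#C[Si](C)(C)C
Why: Sonogashira coupling at the aryl iodide followed by methanolysis of the alkynyl C–Si bond gives the terminal alkyne; the geranyl alkenes are inert to both.

Step 8
Reactants: 12 [4-ethynyl-2-geranylphenoxy]triisopropylsilane
Product: 14 potassium (E)-{2-[3-geranyl-4-(triisopropylsilyloxy)phenyl]ethenyl}trifluoroborate, via E-alkenyl pinacol boronate 13 (not isolated)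
Conditions: HBpin, Cp2Zr(H)Cl (cat.), Et3N (cat.), CH2Cl2, 50 °C; then KHF2, MeOH/H2O, 0 °C, short contact
Reagents that add atoms: pinacolborane CC1(C)OBOC1(C)C; potassium hydrogen difluoride KHF2 [K+].[F-].F
Why: Zirconium-hydride-catalysed hydroboration adds H–B syn and anti-Markovnikov to the terminal alkyne only, which fixes the E geometry, and bifluoride converts the boronate into the trifluoroborate needed for the next coupling.

Step 9
Reactants: 14 potassium (E)-{2-[3-geranyl-4-(triisopropylsilyloxy)phenyl]ethenyl}trifluoroborate; 15 (S)-2-methoxy-2-phenylacetic acid [(S)-O-methylmandelic acid]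
Product: 16 (E)-2-[3-geranyl-4-(triisopropylsilyloxy)phenyl]ethenyl (S)-2-methoxy-2-phenylacetate
Conditions: CuBr (cat.), DMAP, 4 Å molecular sieves, O2 (1 atm), CH2Cl2, 60 °C
Reagents that add atoms: none
Why: Copper-catalysed oxidative C–O coupling of an alkenyltrifluoroborate with a carboxylic acid (Chan–Lam type) forms the enol ester with retention of the E geometry and should not touch the stereocentre of the acid.

Step 10
Reactants: 6 6-hydroxy-2,4-bis(tert-butyldimethylsilyloxy)-3-methylbenzoic acid (in excess); 16 (E)-2-[3-geranyl-4-(triisopropylsilyloxy)phenyl]ethenyl (S)-2-methoxy-2-phenylacetate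
Product: 19 (2R,3R)-5,7-bis(tert-butyldimethylsilyloxy)-2-[3-geranyl-4-(triisopropylsilyloxy)phenyl]-6-methyl-4-oxochroman-3-yl (S)-2-methoxy-2-phenylacetate, via acid chloride 17 (not isolated), via ortho-quinone ketene 18 (not isolated)
Conditions: 6, 1-chloro-N,N,2-trimethylprop-1-en-1-amine, CH2Cl2, 0 °C → rt; then slow addition (syringe pump) to 16 and 1,8-bis(dimethylamino)naphthalene, PhMe, −20 °C → rt
Reagents that add atoms: none
Why: Proposed new method: the hindered base removes HCl from the ortho-hydroxy acid chloride 17 in a 1,4-sense (E1cB) to give the ortho-quinone ketene 18, whose ketene carbon (C4) is attacked by the enol carbon C3 of 16 with rearomatisation of ring A, after which the phenoxide O1 adds to the para-silyloxybenzyl cation at C2; the closest known reaction types are the [4+2] cycloadditions of acylketenes with vinyl ethers, of ortho-quinone ketenes with carbonyl compounds (the reverse of benzodioxinone cleavage), and of ortho-quinone methides with para-oxygenated styrenes. Ring C closes by an intermolecular hetero-[4+2] annulation (O1=C8a–C4a=C4 as the four-atom unit, C2=C3 as the two-atom unit), and if the addition is stepwise the O1–C2 bond forms in a 6-exo-trig sense on the quinone-methide-like cation. C3 is controlled by the (S)-O-methylmandelate, whose phenyl ring should cover one face of the enol carbon, and C2 by the E geometry of 16 (suprafacial addition, or closure anti to the acyloxy group), so that the 2,3-trans ring results by either mechanism. The step needs regioselectivity (C3 and not C2 to the ketene carbon), which the strongly donating para-silyloxyaryl group on C2 should secure over the weakly donating acyloxy group on C3. It needs chemoselectivity for the aryl-conjugated enol ester over the two isolated trisubstituted geranyl alkenes, which benzylic cation stabilisation should secure, and slow addition of 17 keeps the ketene from condensing with itself. The minor (2S,3S)-adduct is a diastereomer because of the mandelate and is removed by chromatography.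

Step 11
Reactants: 19 (2R,3R)-5,7-bis(tert-butyldimethylsilyloxy)-2-[3-geranyl-4-(triisopropylsilyloxy)phenyl]-6-methyl-4-oxochroman-3-yl (S)-2-methoxy-2-phenylacetate
Product: 20 (2R,3R)-5,7-bis(tert-butyldimethylsilyloxy)-2-[3-geranyl-4-(triisopropylsilyloxy)phenyl]-3-hydroxy-6-methylchroman-4-one
Conditions: Yb(OTf)3 (cat.), MeOH/CH2Cl2, 0 °C → rt
Reagents that add atoms: none
Why: Lanthanide-triflate-catalysed methanolysis is selective for α-alkoxy esters because the metal chelates the ester carbonyl and the methoxy oxygen, so the mandelate should leave under near-neutral conditions that neither enolise C3 nor open ring C.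

Step 12
Reactants: 20 (2R,3R)-5,7-bis(tert-butyldimethylsilyloxy)-2-[3-geranyl-4-(triisopropylsilyloxy)phenyl]-3-hydroxy-6-methylchroman-4-one
Product: 21 (2R,3R)-2-{3-[(2E)-3,7-dimethylocta-2,6-dien-1-yl]-4-hydroxyphenyl}-3,5,7-trihydroxy-6-methylchroman-4-one (target)
Conditions: Bu4NF, AcOH, THF, 0 °C
Reagents that add atoms: none
Why: Fluoride cleavage of the three aryl silyl ethers, buffered with acetic acid so that the phenols and the base-sensitive dihydroflavonol never meet a basic medium; both stereocentres and the geranyl alkenes are untouched.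

**Compound list**

1 | 2-methylresorcinol | Cc1c(O)cccc1O | starting material
2 | 1,3-bis(tert-butyldimethylsilyloxy)-2-methylbenzene | Cc1c(O[Si](C)(C)C(C)(C)C)cccc1O[Si](C)(C)C(C)(C)C | intermediate
3 | 2-[3,5-bis(tert-butyldimethylsilyloxy)-4-methylphenyl]-4,4,5,5-tetramethyl-1,3,2-dioxaborolane | Cc1c(O[Si](C)(C)C(C)(C)C)cc(B2OC(C)(C)C(C)(C)O2)cc1O[Si](C)(C)C(C)(C)C | intermediate
4 | 3,5-bis(tert-butyldimethylsilyloxy)-4-methylphenol | Cc1c(O[Si](C)(C)C(C)(C)C)cc(O)cc1O[Si](C)(C)C(C)(C)C | intermediate
5 | 6-hydroxy-2,4-bis(tert-butyldimethylsilyloxy)-3-methylbenzaldehyde | O=Cc1c(O)cc(O[Si](C)(C)C(C)(C)C)c(C)c1O[Si](C)(C)C(C)(C)C | intermediate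
6 | 6-hydroxy-2,4-bis(tert-butyldimethylsilyloxy)-3-methylbenzoic acid | OC(=O)c1c(O)cc(O[Si](C)(C)C(C)(C)C)c(C)c1O[Si](C)(C)C(C)(C)C | intermediate
7 | 4-iodophenol | Oc1ccc(I)cc1 | starting material
8 | geranyl bromide | CC(C)=CCC/C(C)=C/CBr | starting material
9 | 2-[(2E)-3,7-dimethylocta-2,6-dien-1-yl]-4-iodophenol | CC(C)=CCC/C(C)=C/Cc1cc(I)ccc1O | intermediate
10 | [2-geranyl-4-iodophenoxy]triisopropylsilane | CC(C)=CCC/C(C)=C/Cc1cc(I)ccc1O[Si](C(C)C)(C(C)C)C(C)C | intermediate
11 | {[3-geranyl-4-(triisopropylsilyloxy)phenyl]ethynyl}trimethylsilane | CC(C)=CCC/C(C)=C/Cc1cc(C#C[Si](C)(C)C)ccc1O[Si](C(C)C)(C(C)C)C(C)C | intermediate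
12 | [4-ethynyl-2-geranylphenoxy]triisopropylsilane | CC(C)=CCC/C(C)=C/Cc1cc(C#C)ccc1O[Si](C(C)C)(C(C)C)C(C)C | intermediate
13 | 2-{(E)-2-[3-geranyl-4-(triisopropylsilyloxy)phenyl]ethenyl}-4,4,5,5-tetramethyl-1,3,2-dioxaborolane | CC(C)=CCC/C(C)=C/Cc1cc(/C=C/B2OC(C)(C)C(C)(C)O2)ccc1O[Si](C(C)C)(C(C)C)C(C)C | intermediate
14 | potassium (E)-{2-[3-geranyl-4-(triisopropylsilyloxy)phenyl]ethenyl}trifluoroborate | CC(C)=CCC/C(C)=C/Cc1cc(/C=C/[B-](F)(F)F)ccc1O[Si](C(C)C)(C(C)C)C(C)C.[K+] | intermediate
15 | (S)-2-methoxy-2-phenylacetic acid | CO[C@@H](c1ccccc1)C(=O)O | starting material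
16 | (E)-2-[3-geranyl-4-(triisopropylsilyloxy)phenyl]ethenyl (S)-2-methoxy-2-phenylacetate | CC(C)=CCC/C(C)=C/Cc1cc(/C=C/OC(=O)[C@@H](OC)c2ccccc2)ccc1O[Si](C(C)C)(C(C)C)C(C)C | intermediate
17 | 6-hydroxy-2,4-bis(tert-butyldimethylsilyloxy)-3-methylbenzoyl chloride | ClC(=O)c1c(O)cc(O[Si](C)(C)C(C)(C)C)c(C)c1O[Si](C)(C)C(C)(C)C | intermediate
18 | 3,5-bis(tert-butyldimethylsilyloxy)-4-methyl-6-(oxomethylidene)cyclohexa-2,4-dien-1-one | O=C=C1C(=O)C=C(O[Si](C)(C)C(C)(C)C)C(C)=C1O[Si](C)(C)C(C)(C)C | intermediate
19 | (2R,3R)-5,7-bis(tert-butyldimethylsilyloxy)-2-[3-geranyl-4-(triisopropylsilyloxy)phenyl]-6-methyl-4-oxochroman-3-yl (S)-2-methoxy-2-phenylacetate | CC(C)=CCC/C(C)=C/Cc1cc([C@H]2Oc3cc(O[Si](C)(C)C(C)(C)C)c(C)c(O[Si](C)(C)C(C)(C)C)c3C(=O)[C@@H]2OC(=O)[C@@H](OC)c2ccccc2)ccc1O[Si](C(C)C)(C(C)C)C(C)C | intermediate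
20 | (2R,3R)-5,7-bis(tert-butyldimethylsilyloxy)-2-[3-geranyl-4-(triisopropylsilyloxy)phenyl]-3-hydroxy-6-methylchroman-4-one | CC(C)=CCC/C(C)=C/Cc1cc([C@H]2Oc3cc(O[Si](C)(C)C(C)(C)C)c(C)c(O[Si](C)(C)C(C)(C)C)c3C(=O)[C@@H]2O)ccc1O[Si](C(C)C)(C(C)C)C(C)C | intermediate
21 | (2R,3R)-2-{3-[(2E)-3,7-dimethylocta-2,6-dien-1-yl]-4-hydroxyphenyl}-3,5,7-trihydroxy-6-methylchroman-4-one | CC(C)=CCC/C(C)=C/Cc1cc([C@H]2Oc3cc(O)c(C)c(O)c3C(=O)[C@@H]2O)ccc1O | target

**Count**

Total steps: 12. Longest linear sequence: 8 steps (steps 5 to 12); the ring A branch (steps 1 to 4) joins at step 10.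

**Steps most likely to fail**

1. Step 10. The ketene may condense with itself faster than the only moderately nucleophilic alkene captures it, the alkene may attack through C2 instead of C3, or face selection by the auxiliary may be weak.
 Fallback (known chemistry, ring C made in two separate bond-forming events): setting out from aldehyde 5 and alkyne 12, rhodium-catalysed alkyne hydroacylation ([RhCl(cod)]2, 1,1'-bis(diphenylphosphino)ferrocene Fe(C5H4PPh2)2, Na2CO3, PhMe, 80 °C) should give the E-configured 2'-hydroxychalcone F1. Methoxymethylation of its hydrogen-bonded phenol (MOMCl, iPr2NEt, CH2Cl2) gives the 2'-O-methoxymethyl chalcone F2. Juliá–Colonna epoxidation (poly-L-leucine, urea·H2O2, DBU, THF), a nucleophilic epoxidation that leaves the geranyl alkenes alone, gives the (2R,3S)-epoxy ketone F3. Brief treatment with HCl in MeOH/THF at 0 °C removes the acetal and lets the freed phenol open the epoxide at the benzylic carbon with inversion. This gives 20, where the route is rejoined before step 12.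

2. Step 11. The Lewis acid may cause loss or migration of the aryl silyl groups (above all the one on O5 next to the ketone), or methanolysis of the hindered ester may be sluggish.
 Fallback: from 19 the order of the two deprotections is reversed. Bu4NF/AcOH (THF, 0 °C) first gives the free-phenol mandelate F4. The ester is then cleaved by lipase-catalysed alcoholysis (immobilised Candida antarctica lipase B, MeOH, tert-butyl methyl ether, 30 °C), which arrives at 21.

3. Step 5. O-alkylation, double alkylation or attack through the tertiary allylic terminus may compete with the wanted ortho-C-alkylation.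
 Fallback: from 7 and 8, Williamson O-alkylation (K2CO3, acetone, reflux) gives geranyl 4-iodophenyl ether F5. An acid-clay-promoted 1,3-shift of the allyl group from oxygen to the ortho carbon (montmorillonite K10 clay, nominally Al2Si4O10(OH)2·nH2O, CH2Cl2, rt) then gives 9.

**Further compounds**

F1 | step 10 | (E)-1-[6-hydroxy-2,4-bis(tert-butyldimethylsilyloxy)-3-methylphenyl]-3-[3-geranyl-4-(triisopropylsilyloxy)phenyl]prop-2-en-1-one | CC(C)=CCC/C(C)=C/Cc1cc(/C=C/C(=O)c2c(O)cc(O[Si](C)(C)C(C)(C)C)c(C)c2O[Si](C)(C)C(C)(C)C)ccc1O[Si](C(C)C)(C(C)C)C(C)C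
F2 | step 10 | (E)-1-[6-(methoxymethoxy)-2,4-bis(tert-butyldimethylsilyloxy)-3-methylphenyl]-3-[3-geranyl-4-(triisopropylsilyloxy)phenyl]prop-2-en-1-one | CC(C)=CCC/C(C)=C/Cc1cc(/C=C/C(=O)c2c(OCOC)cc(O[Si](C)(C)C(C)(C)C)c(C)c2O[Si](C)(C)C(C)(C)C)ccc1O[Si](C(C)C)(C(C)C)C(C)C
F3 | step 10 | {(2R,3S)-3-[3-geranyl-4-(triisopropylsilyloxy)phenyl]oxiran-2-yl}[6-(methoxymethoxy)-2,4-bis(tert-butyldimethylsilyloxy)-3-methylphenyl]methanone | CC(C)=CCC/C(C)=C/Cc1cc([C@@H]2O[C@H]2C(=O)c2c(OCOC)cc(O[Si](C)(C)C(C)(C)C)c(C)c2O[Si](C)(C)C(C)(C)C)ccc1O[Si](C(C)C)(C(C)C)C(C)C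
F4 | step 11 | (2R,3R)-2-(3-geranyl-4-hydroxyphenyl)-5,7-dihydroxy-6-methyl-4-oxochroman-3-yl (S)-2-methoxy-2-phenylacetate | CC(C)=CCC/C(C)=C/Cc1cc([C@H]2Oc3cc(O)c(C)c(O)c3C(=O)[C@@H]2OC(=O)[C@@H](OC)c2ccccc2)ccc1O
F5 | step 5 | geranyl 4-iodophenyl ether | CC(C)=CCC/C(C)=C/COc1ccc(I)cc1
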